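The constants are not on the table, so you take what you need from the runs.

| flask | substrate | solid partner | remark | time |
|---|---|---|---|---|
| amber | 30 mM (fed, over 4.0 d) | 30 mM | run made earlier |  |
| ochre | 10 mM (fed, over 4.0 d) | 30 mM | run made earlier |  |
| Saturday's | 20 mM (fed, over 4.0 d) | 30.0 mM |  | 25 d |
| Friday's | 20 mM (fed, over 4.0 d) | 39.0 mM |  | 25 d |

- amber (time / d: target / %, substrate / %, open intermediate / %): 0.625: 0.5, 14.1, 1.0; 1.04: 1.8, 20.9, 5.3; 1.67: 2.1, 29.0, 8.1; 2.50: 10.8, 39.3, 14.5; 4.00: 24.6, 51.3, 27.7; 6.00: 33.0, 22.5, 42.1; 8.00: 36.1, 11.3, 52.3
- ochre (time / d: target / %, substrate / %, open intermediate / %): 0.625: 0.2, 14.1, 2.1; 1.04: 0.6, 20.9, 4.2; 1.67: 3.3, 29.5, 8.5; 2.50: 10.5, 39.5, 13.0; 4.00: 25.9, 49.4, 23.3; 6.00: 42.7, 21.4, 36.3; 8.00: 53.2, 11.3, 42.0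

(each reading ± 1 percentage point)

- at the start none of the solid partner is in solution
- a reading or a percentage of target counts all its forms, free or not
- percentages count the whole charge, also what has not yet gone in

- which of these there is most of at the end, counted by the substrate in it, Saturday's (target / substrate / open intermediate)
- which of these there is most of at the end, counted by the substrate in it, Friday's (target / substrate / open intermediate)
- how much there is at the end of the one of these that leads, in percent of the substrate charged: Saturday's
- how much there is at the end of the one of these that leads, in percent of the substrate charged: Friday's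

Start with the clock. After its feed, amber's substrate halves every 1.83 d, a reading, and 21.0 d follow the feed in Saturday's flask. So count the end as target and open intermediate, and ask how much target there is.

Treat solid partner as the limiting reagent and take as its yield amber's last [target] divided by the partner charged, a reading: 0.361. Saturday's target then comes to 54.2%.

But ochre, with the same partner, stood at 5.32 mM at 8.00 d, less than amber's 10.8 mM, and both were still rising. So run each out. Let c be the gain of target in one step of 2.00 d, divided by the mean open intermediate held, and c′ the same for the next step. If c keeps falling by that factor, the remaining steps sum to c′·c′/(c − c′), and the rest of the charge turns to target by the share 1 − exp(−sum).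

amber: c = 0.241, c′ = 0.0657, sum 0.0246, final [target] 11.3 mM

ochre: c = 0.564, c′ = 0.268, sum 0.243, final [target] 6.33 mM

Amber's last gain is 3.1 percentage points against a scatter of 1 point, which looks fatal, but its tail adds just 0.467 mM.

Saturday's 20 mM lies midway between the two charges, so take the midpoint. This gives the partner's yield, mM of target finally made per mM of solid partner charged, 0.294. A straight line through two runs is a doubt I keep, and so is holding the yield at Friday's 39.0 mM, since amber had 30 mM of partner and ochre 30 mM. I commit anyway:

Saturday's: target 44.1%, so open intermediate leads with 55.9%

Friday's: target leads with 57.3%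

The forecast gave target at 52% for Saturday's, where I have open intermediate ahead, and target at 62% for Friday's, reasoning “That suggests partner is consumed”.

Saturday's flask gives open intermediate at 55.7%. Friday's flask gives target at 56.4%.

    substrate → open intermediate (k = 4.60 × 10⁻⁶ s⁻¹)
    fresh partner → second intermediate (k = 1.30 × 10⁻⁴ s⁻¹)
    open intermediate + second intermediate → target (k = 7.80 × 10⁻⁴ M⁻¹ s⁻¹)
    2 second intermediate → homo product (k = 3.70 × 10⁻⁴ M⁻¹ s⁻¹)
    crystals ⇌ target, rate k5*(cs5 - [target]) while solid is left; crystals form when [target] > cs5 (solubility = 8.80 mM, k = 9.00 × 10⁻⁵ s⁻¹)
    solid partner ⇌ fresh partner, rate k6*(cs6 - [fresh partner]) while solid is left; crystals form when [fresh partner] > cs6 (solubility = 11.0 mM, k = 1.20 × 10⁻⁵ s⁻¹)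

The partner's yield comes out at 0.296 in Saturday's flask and 0.289 in Friday's, beside the 0.294 carried. Now take a neighbour of Friday's, charged with 23 mM of solid partner, the substrate unchanged. The carried yield gives this neighbour 33.8% target, and the rest of its charge stays open intermediate. The neighbour ends with target at 35.7%, and open intermediate leads at 64.3%.

Readings and results were generated by integration from invented constants; noise was put on by code.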